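**Retrosynthetic overview**
- The free 4'-OH is revealed last by hydrogenolysis of a benzyl ether, so the four methyl ethers never meet a dealkylating reagent.
- Ring C (the 4-pyranone) is the only ring built. It is closed at O1–C2 by oxidative cyclisation of a 2'-hydroxychalcone.
- Key C–C bond (C2–C3 of the flavone): Claisen–Schmidt aldol condensation of 2'-hydroxy-3',4',5',6'-tetramethoxyacetophenone with 4-(benzyloxy)benzaldehyde.
- The acetophenone comes from ortho-acylation (Fries) of 2,3,4,5-tetramethoxyphenol at its only free ring position.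
- That phenol comes from 2,3,4-trimethoxybenzaldehyde by CHO→OH, O-methylation, formylation and CHO→OH. Rings A and B are bought as benzenes, and ring C is formed in step 7.

Assumption: the target has no stereocentre, stereogenic axis or stereogenic double bond. It is one achiral compound, no enantiocontrol is needed, and the SMILES is taken as drawn.

**Step 1**
Reactants: 1 2,3,4-trimethoxybenzaldehyde
Product: 3 2,3,4-trimethoxyphenol, via 2,3,4-trimethoxyphenyl formate 2 (not isolated)
Conditions: 30% aq H2O2 (1.3 equiv), cat. conc. H2SO4, MeOH, rt, 16 h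
Reagents that add atoms: hydrogen peroxide, OO
Why: In this acid-catalysed Dakin/Baeyer–Villiger oxidation the aryl group, which carries ortho and para methoxy donors, migrates in preference to hydride, and formate 2 is methanolysed in the same flask; no stereocentre is formed.

**Step 2**
Reactants: 3 2,3,4-trimethoxyphenol
Product: 4 1,2,3,4-tetramethoxybenzene
Conditions: MeI (1.5 equiv), K2CO3 (2 equiv), acetone, reflux, 6 h
Reagents that add atoms: iodomethane, CI
Why: This is a Williamson O-methylation (SN2) of the only acidic OH and has no competing site; no stereocentre is formed.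

**Step 3**
Reactants: 4 1,2,3,4-tetramethoxybenzene
Product: 7 2,3,4,5-tetramethoxybenzaldehyde, via 2,3,4,5-tetramethoxyphenyllithium 5 (not isolated), via lithium hemiaminal alkoxide 6 (not isolated)
Conditions: n-BuLi (1.2 equiv), TMEDA (1.2 equiv), THF, 0 °C to rt, 2 h; DMF (2 equiv), 0 °C to rt; 1 M HCl
Reagents that add atoms: N,N-dimethylformamide, CN(C)C=O
Why: In this directed ortho-metalation/DMF formylation the two ring C–H positions of 4 are equivalent by symmetry and each lies ortho to OMe, so only one aryllithium can form, and adduct 6 survives until the acid quench, which prevents over-addition.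

**Step 4**
Reactants: 7 2,3,4,5-tetramethoxybenzaldehyde
Product: 9 2,3,4,5-tetramethoxyphenol, via 2,3,4,5-tetramethoxyphenyl formate 8 (not isolated)
Conditions: mCPBA (1.3 equiv), CH2Cl2, 0 °C to rt, 6 h; aq Na2S2O3/NaHCO3 wash; crude 8, K2CO3 (0.2 equiv), MeOH, N2, rt, 30 min; 1 M HCl
Reagents that add atoms: 3-chloroperoxybenzoic acid (mCPBA), O=C(OO)c1cccc(Cl)c1
Why: This Baeyer–Villiger oxidation proceeds by aryl migration (ortho and para OMe donors), and the very electron-rich phenol 9 is released by methanolysis only after the peracid has been destroyed, so it cannot be over-oxidised to a quinone.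

**Step 5**
Reactants: 9 2,3,4,5-tetramethoxyphenol
Product: 11 2'-hydroxy-3',4',5',6'-tetramethoxyacetophenone, via 2,3,4,5-tetramethoxyphenyl acetate 10 (not isolated)
Conditions: Ac2O (1.5 equiv), BF3·OEt2 (3 equiv), AcOH, 70 °C, 2 h; ice-water
Reagents that add atoms: acetic anhydride, CC(=O)OC(C)=O
Why: O-Acetylation is followed by a BF3-promoted Fries rearrangement (Friedel–Crafts C-acylation), and because the para position is blocked and only one ring carbon bears hydrogen (ortho to the oxygen, activated by ortho and para OMe), the hydrogen-bonded o-hydroxyketone 11 is the only possible C-acyl product.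

**Step 6**
Reactants: 11 2'-hydroxy-3',4',5',6'-tetramethoxyacetophenone; 12 4-(benzyloxy)benzaldehyde
Product: 14 (E)-4-benzyloxy-2'-hydroxy-3',4',5',6'-tetramethoxychalcone, via racemic aldol adduct 13 (not isolated)
Conditions: KOH (10 equiv, 50% aq), EtOH–THF, N2, rt, 36–48 h; 1 M HCl, 0 °C
Reagents that add atoms: none
Why: In this Claisen–Schmidt crossed aldol condensation 12 cannot enolise, so only the methyl ketone enolate of 11 acts as donor, and E1cB dehydration of 13 removes its racemic carbinol centre and gives the thermodynamic E-enone.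

**Step 7**
Reactants: 14 (E)-4-benzyloxy-2'-hydroxy-3',4',5',6'-tetramethoxychalcone
Product: 17 4'-benzyloxy-5,6,7,8-tetramethoxyflavone, via 4'-benzyloxy-5,6,7,8-tetramethoxyflavanone 15 (not isolated), via 3-iodoflavanone 16 (not isolated)
Conditions: I2 (0.1 equiv), DMSO, 125 °C, 3 h; aq Na2S2O3
Reagents that add atoms: none
Why: In the I2/DMSO oxidative cyclisation, intramolecular oxa-Michael addition gives 15, alpha-iodination gives 16 and loss of HI gives the 4-pyranone while DMSO reoxidises HI to I2; ring A has no free position to iodinate, and the transient stereocentres are erased.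

**Step 8**
Reactants: 17 4'-benzyloxy-5,6,7,8-tetramethoxyflavone
Product: 18 4'-hydroxy-5,6,7,8-tetramethoxyflavone
Conditions: H2 (1 atm), 10% Pd/C, EtOAc–MeOH 1:1, rt, 3 h
Reagents that add atoms: none
Why: Catalytic hydrogenolysis cleaves only the benzylic C–O bond, since aryl methyl ethers and the cross-conjugated pyranone are inert at 1 atm and rt, and the product is achiral, so no configuration has to be set.

**Compound list**
1 | 2,3,4-trimethoxybenzaldehyde | COc1ccc(C=O)c(OC)c1OC | starting material
2 | 2,3,4-trimethoxyphenyl formate | COc1ccc(OC=O)c(OC)c1OC | intermediate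
3 | 2,3,4-trimethoxyphenol | COc1ccc(O)c(OC)c1OC | intermediate
4 | 1,2,3,4-tetramethoxybenzene | COc1ccc(OC)c(OC)c1OC | intermediate
5 | 2,3,4,5-tetramethoxyphenyllithium | [Li]c1cc(OC)c(OC)c(OC)c1OC | intermediate
6 | lithium (dimethylamino)(2,3,4,5-tetramethoxyphenyl)methanolate (racemic) | [Li+].[O-]C(N(C)C)c1cc(OC)c(OC)c(OC)c1OC | intermediate
7 | 2,3,4,5-tetramethoxybenzaldehyde | COc1cc(C=O)c(OC)c(OC)c1OC | intermediate
8 | 2,3,4,5-tetramethoxyphenyl formate | COc1cc(OC=O)c(OC)c(OC)c1OC | intermediate
9 | 2,3,4,5-tetramethoxyphenol | COc1cc(O)c(OC)c(OC)c1OC | intermediate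
10 | 2,3,4,5-tetramethoxyphenyl acetate | COc1cc(OC(C)=O)c(OC)c(OC)c1OC | intermediate
11 | 2'-hydroxy-3',4',5',6'-tetramethoxyacetophenone, i.e. 1-(2-hydroxy-3,4,5,6-tetramethoxyphenyl)ethanone | CC(=O)c1c(O)c(OC)c(OC)c(OC)c1OC | intermediate
12 | 4-(benzyloxy)benzaldehyde | O=Cc1ccc(OCc2ccccc2)cc1 | starting material
13 | 3-[4-(benzyloxy)phenyl]-3-hydroxy-1-(2-hydroxy-3,4,5,6-tetramethoxyphenyl)propan-1-one (racemic aldol adduct) | COc1c(OC)c(OC)c(C(=O)CC(O)c2ccc(OCc3ccccc3)cc2)c(O)c1OC | intermediate
14 | (E)-4-benzyloxy-2'-hydroxy-3',4',5',6'-tetramethoxychalcone | COc1c(OC)c(OC)c(C(=O)/C=C/c2ccc(OCc3ccccc3)cc2)c(O)c1OC | intermediate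
15 | 4'-benzyloxy-5,6,7,8-tetramethoxyflavanone (racemic) | COc1c(OC)c(OC)c2C(=O)CC(c3ccc(OCc4ccccc4)cc3)Oc2c1OC | intermediate
16 | 4'-benzyloxy-3-iodo-5,6,7,8-tetramethoxyflavanone (racemic, transient, relative configuration of no consequence) | COc1c(OC)c(OC)c2C(=O)C(I)C(c3ccc(OCc4ccccc4)cc3)Oc2c1OC | intermediate
17 | 4'-benzyloxy-5,6,7,8-tetramethoxyflavone | COc1c(OC)c(OC)c2c(=O)cc(-c3ccc(OCc4ccccc4)cc3)oc2c1OC | intermediate
18 | 4'-hydroxy-5,6,7,8-tetramethoxyflavone (achiral) | COc1c(OC)c(OC)c2c(=O)cc(-c3ccc(O)cc3)oc2c1OC | target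

**Totals**
Total step count: 8.
Longest linear sequence: 8 steps (1 to 18). Compound 12 is bought and enters at step 6.

**Three steps most likely to fail (in route order)**

**Step 5.** The risks are the crowded last ring position, Lewis-acid cleavage of the OMe next to the new carbonyl, and darkening of the very electron-rich phenol. The fallback sets out from 9 and returns at 11, and it replaces electrophilic acylation by an aryl anion.
- Compound 9 is protected with MOMCl/i-Pr2NEt in CH2Cl2 as 1-(methoxymethoxy)-2,3,4,5-tetramethoxybenzene F1.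
- n-BuLi in THF at 0 °C removes the only ring hydrogen, which is flanked by OMOM and OMe, to give 2-(methoxymethoxy)-3,4,5,6-tetramethoxyphenyllithium F2.
- N-Methoxy-N-methylacetamide acylates this to 1-[2-(methoxymethoxy)-3,4,5,6-tetramethoxyphenyl]ethanone F3.
- HCl in MeOH at rt removes the acetal and gives 11 without any Lewis acid touching the methyl ethers.

**Step 6.** The risks are a di-ortho-substituted, slowly reacting ketone, incomplete conversion, and chalcone/flavanone mixtures. Any 15 present is carried through step 7 all the same. The fallback sets out from 11 and returns at 17, skipping 14 and step 7, and it uses an intermolecular Claisen-type C-acylation instead of the aldol.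
- Compound 11 is treated with LiHMDS (4 equiv) in THF at −78 °C and then with bought 4-(benzyloxy)benzoyl chloride, O=C(Cl)c1ccc(OCc2ccccc2)cc1 (1 equiv).
- This gives 1-[4-(benzyloxy)phenyl]-3-(2-hydroxy-3,4,5,6-tetramethoxyphenyl)propane-1,3-dione F4.
- Cyclodehydration with cat. p-TsOH in refluxing toluene gives 17 directly at the flavone oxidation level.

**Step 7.** The risks are HI-induced loss of the 5-O-methyl group at 125 °C, partial debenzylation, and stalling at the flavanone. The fallback sets out from 14 and returns at 17, and it separates ring closure from dehydrogenation and uses no iodine.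
- Compound 14 is isomerised with NaOAc in refluxing EtOH (oxa-Michael). Flavanone 15 is isolated and recovered 14 is recycled.
- Compound 15 is dehydrogenated by hydride abstraction with DDQ (1.5 equiv) in refluxing dioxane to give 17.
- This fallback makes no compound that the list lacks, hence the entry none F0.

**Further compounds**
F1 | step 5 | 1-(methoxymethoxy)-2,3,4,5-tetramethoxybenzene | COCOc1cc(OC)c(OC)c(OC)c1OC
F2 | step 5 | 2-(methoxymethoxy)-3,4,5,6-tetramethoxyphenyllithium | [Li]c1c(OCOC)c(OC)c(OC)c(OC)c1OC
F3 | step 5 | 1-[2-(methoxymethoxy)-3,4,5,6-tetramethoxyphenyl]ethanone | CC(=O)c1c(OCOC)c(OC)c(OC)c(OC)c1OC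
F4 | step 6 | 1-[4-(benzyloxy)phenyl]-3-(2-hydroxy-3,4,5,6-tetramethoxyphenyl)propane-1,3-dione | COc1c(OC)c(OC)c(C(=O)CC(=O)c2ccc(OCc3ccccc3)cc2)c(O)c1OC
F0 | step 7 | none | none
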